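**Retrosynthetic overview**
1. Feature: the only ring is a cyclohexanone (C1–C6). Its C1 carries a cross-conjugated divinyl ketone in which the C8 carbonyl stands between alkenyl carbon C7 (exo-methylene) and alkenyl carbon C9 of the E-C9=C10 alkene, which ends at the hydroperoxy carbon C11. C8 can therefore be supplied as carbon monoxide.
2. The last operation frees the O–H groups (two silyl ethers, one peroxy ketal). Before it, C7–C8 and C8–C9 are made together by carbonylative Stille coupling of enol triflate 18, CO 24 and E-alkenylstannane 23.
3. Triflate 18 comes from (R)-carvone 1, which supplies the ring and C1. The isopropenyl group becomes acetyl and then the C7 enol triflate while C5 is still a protected alcohol. C3/C4 are set by hydroxyl-directed α-epoxidation and diaxial hydrolysis at the epoxy-ketone stage, and C6–O by soft enolisation and Rubottom oxidation.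
4. Stannane 23 comes from 2-methylbut-3-yn-2-ol 19 by perhydrolysis, ketalisation with 2-methoxypropene 21 and Pd-catalysed hydrostannation.
5. Rings: none is formed; the carvone six-membered ring is carried through unchanged.

Key step: step 16

Remark 1 (locants): ring C1 (side chain), C2 (CH2), C3 (CHOH), C4 (C(CH3)OH), C5 (C=O), C6 (CH–O-acyl); chain C7–C11. α is the ring face bearing the C1 side chain and β the other face. The target has C3-OH β, C4-OH α (CH3 β) and C6-O β, which is (1S,3R,4S,6S) in these locants.
Remark 2 (assumption): the tertiary C4 hydroxyl is carried through the coupling as a second triethylsilyl ether, because the soft enolisation of step 10 would silylate it anyway. Dimethyldioxirane is used as its acetone solution (from Oxone and acetone). TES = triethylsilyl, TMS = trimethylsilyl, Tf = trifluoromethanesulfonyl.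

**Route**

Step 1
Reactants: 1 (R)-(−)-carvone
Product: 2 (−)-cis-carveol (C5-OH α, cis to the C1 isopropenyl group)
Conditions: NaBH4, CeCl3·7H2O, MeOH, −20 → 0 °C
Reagents that add atoms: none
Why: Luche reduction: the cerium-modified borohydride adds 1,2 and axially to the half-chair with equatorial isopropenyl, so the temporary C5 carbinol should form pseudo-equatorial and cis (α) to the C1 substituent.

Step 2
Reactants: 2 (−)-cis-carveol
Product: 3 cis-carveol α-epoxide (C3–C4 epoxide, C5-OH and C1 isopropenyl all on the α face)
Conditions: VO(acac)2 (cat.), t-BuOOH, CH2Cl2, 0 °C → rt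
Reagents that add atoms: tert-butyl hydroperoxide, CC(C)(C)OO
Why: Hydroxyl-directed vanadium-catalysed epoxidation: the C5 vanadate ester delivers oxygen only to the allylic C3=C4 alkene and only syn to the hydroxyl, which fixes C4–O α (final) and C3–O α (inverted in step 8) and leaves the isopropenyl group untouched.

Step 3
Reactants: 3 cis-carveol α-epoxide
Product: 4 C5 triethylsilyl ether of 3
Conditions: TESCl, imidazole, CH2Cl2, 0 °C → rt
Reagents that add atoms: chlorotriethylsilane, CC[Si](Cl)(CC)CC
Why: Standard silyl ether formation removes the only acidic O–H before the strong base of step 5 and keeps C5 at the alcohol level, so that the acetyl group will be the only ketone when it is enolised.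

Step 4
Reactants: 4 C5 triethylsilyl ether of 3
Product: 6 C1-acetyl compound (methyl ketone; C3–C4 α-epoxide; C5-OTES α), via secondary ozonide 5 (not isolated)
Conditions: O3, CH2Cl2, −78 °C; then PPh3, −78 °C → rt
Reagents that add atoms: ozone, [O-][O+]=O
Why: Ozonolysis (Criegee mechanism) with reductive work-up cleaves the isopropenyl group, the only C=C left, to the acetyl group, while epoxide and silyl ether are inert to ozone and C1 stays equatorial.

Step 5
Reactants: 6 C1-acetyl compound
Product: 8 C7 enol triflate (C3–C4 α-epoxide; C5-OTES α), via potassium enolate 7 (not isolated)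
Conditions: KHMDS (1.05 equiv), THF, −78 °C; then Comins' reagent, −78 °C
Reagents that add atoms: N-(5-chloropyridin-2-yl)bis(trifluoromethanesulfonimide), Clc1ccc(nc1)N(S(=O)(=O)C(F)(F)F)S(=O)(=O)C(F)(F)F
Why: Kinetic enolate O-triflation: the bulky amide base removes a methyl proton rather than the hindered C1–H, and the reactive triflimide traps the enolate at −78 °C before it equilibrates, so C7 and its methylene come from the acetyl group and C1 is not touched (no excess base, to avoid elimination to the alkyne).

Step 6
Reactants: 8 C7 enol triflate (C5-OTES)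
Product: 9 C7 enol triflate epoxy alcohol (C5-OH α)
Conditions: HF·pyridine, pyridine, THF, 0 °C
Reagents that add atoms: none
Why: Buffered fluoride desilylation cleaves the secondary TES ether through Si–F bond formation under conditions that trisubstituted epoxides and enol triflates are known to withstand.

Step 7
Reactants: 9 C7 enol triflate epoxy alcohol
Product: 10 C7 enol triflate epoxy ketone (C3–C4 α-epoxide cis to the C1 substituent; C5 ketone)
Conditions: TPAP (cat.), NMO, 4 Å MS, CH2Cl2, rt
Reagents that add atoms: none
Why: Ley–Griffith oxidation is neutral and gives the epoxy ketone diastereomer with the epoxide cis to the C1 group, which direct nucleophilic epoxidation of carvone does not provide.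

Step 8
Reactants: 10 C7 enol triflate epoxy ketone
Product: 11 C7 enol triflate diol ketone (C3-OH β, C4-OH α, C5 ketone)
Conditions: HClO4 (cat., aq.), THF/H2O, 0 °C → rt
Reagents that add atoms: water, O
Why: Acid-catalysed anti hydrolysis of an α,β-epoxy ketone: water should attack C3 from the β face because C3 is secondary, is remote from the cation-destabilising carbonyl, and lies on the trans-diaxial (Fürst–Plattner) path of the half-chair with equatorial C1 group, so C3 is inverted to β-OH and C4–O stays α; doing this after the C5 oxidation also avoids having to tell two secondary carbinols apart.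

Step 9
Reactants: 11 C7 enol triflate diol ketone
Product: 12 3,4-bis(triethylsilyl) ether of 11
Conditions: TESOTf (2.5 equiv), 2,6-lutidine, CH2Cl2, −78 → 0 °C
Reagents that add atoms: triethylsilyl trifluoromethanesulfonate, CC[Si](CC)(CC)OS(=O)(=O)C(F)(F)F
Why: Silyl triflate silylation is strong enough for the tertiary C4 carbinol as well as C3-OH, and capping both blocks retro-aldol and α-ketol pathways, keeps the α-oriented C4 oxygen from intercepting the later acylpalladium species, and leaves TMS versus TES as a clean difference in step 11.

Step 10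
Reactants: 12 3,4-bis(triethylsilyl) ether
Product: 13 C5 trimethylsilyl enol ether (C5=C6) of 12
Conditions: TMSOTf, Et3N, CH2Cl2, 0 °C
Reagents that add atoms: trimethylsilyl trifluoromethanesulfonate, C[Si](C)(C)OS(=O)(=O)C(F)(F)F
Why: Soft enolisation (silyl triflate with amine) can only run towards C6 because C4 is quaternary, and it avoids the amide bases that would eliminate the 1-substituted vinyl triflate to an alkyne.

Step 11
Reactants: 13 C5 trimethylsilyl enol ether
Product: 16 C6β-hydroxy ketone (C3-OTES β; C4-OTES α; C7 enol triflate), via silyloxy epoxide 14 (not isolated), via C6 trimethylsilyloxy ketone 15 (not isolated)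
Conditions: DMDO, acetone/CH2Cl2, −78 → −20 °C; then citric acid (cat.), MeOH, 0 °C
Reagents that add atoms: dimethyldioxirane, CC1(C)OO1
Why: Rubottom oxidation (dioxirane variant): the electron-rich enol ether is epoxidised in preference to the electron-poor vinyl triflate, from the β face anti to the neighbouring C1 substituent and to the axial C4-OTES; silyl migration and selective TMS methanolysis should then give the equatorial C6β-OH, trans to C1, which is also the thermodynamically preferred epimer.

Step 12
Reactants: 16 C6β-hydroxy ketone; 17 isovaleryl chloride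
Product: 18 C7 enol triflate of the fully oxidised core (C3-OTES β, C4-OTES α, C5 ketone, C6β isovalerate)
Conditions: pyridine, DMAP (cat.), CH2Cl2, 0 °C
Reagents that add atoms: isovaleryl chloride (17), CC(C)CC(=O)Cl
Why: DMAP-catalysed acylation of the only free, equatorial secondary hydroxyl under mild base, which avoids enediol transposition of the α-ketol and keeps C6 in its stable trans-diequatorial arrangement.

Step 13
Reactants: 19 2-methylbut-3-yn-2-ol
Product: 20 3-hydroperoxy-3-methylbut-1-yne
Conditions: H2O2 (50 % aq.), H2SO4, 0 °C (kept in solution, shielded)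
Reagents that add atoms: hydrogen peroxide, OO
Why: Acid-catalysed perhydrolysis (SN1) of a tertiary propargylic alcohol: the tertiary cation is captured by the large excess of hydrogen peroxide, a long-known entry to acetylenic hydroperoxides.

Step 14
Reactants: 20 3-hydroperoxy-3-methylbut-1-yne; 21 2-methoxypropene
Product: 22 3-(2-methoxypropan-2-ylperoxy)-3-methylbut-1-yne
Conditions: PPTS (cat.), CH2Cl2, 0 °C
Reagents that add atoms: 2-methoxypropene (21), C=C(C)OC
Why: Acid-catalysed addition of the hydroperoxide O–H to the enol ether (peroxy ketal protection) removes the reducible, metal-sensitive OOH proton and gives a group that very mild aqueous acid takes off again.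

Step 15
Reactants: 22 alkynyl peroxy ketal
Product: 23 (E)-tributyl[3-(2-methoxypropan-2-ylperoxy)-3-methylbut-1-enyl]stannane
Conditions: Bu3SnH (slow addition), PdCl2(PPh3)2 (cat.), THF, 0 °C
Reagents that add atoms: tributyltin hydride, CCCC[SnH](CCCC)CCCC
Why: Palladium-catalysed syn-hydrostannation: the fully substituted propargylic carbon steers tin to the terminal carbon and syn addition gives the E-alkene, and the non-radical pathway avoids the stannyl radicals that would attack the O–O bond.

Step 16
Reactants: 18 C7 enol triflate of the fully oxidised core; 23 E-alkenylstannane; 24 carbon monoxide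
Product: 25 protected target (C11 peroxy ketal, C3 and C4 TES ethers, C6 isovalerate)
Conditions: Pd2(dba)3·CHCl3 (cat.), AsPh3 (cat.), LiCl (3 equiv), CO (3 atm), NMP, 40 °C, dark
Reagents that add atoms: carbon monoxide (24), [C-]#[O+]
Why: Pd(0) adds oxidatively to the C7–OTf bond, chloride replaces triflate on palladium, CO migrates into the Pd–C7 bond to give the acylpalladium chloride (C7–C8), stannane 23 hands over its tin-bearing carbon C9, and reductive elimination makes C8–C9 and returns Pd(0). The closest known reaction type is the carbonylative Stille coupling of enol triflates with alkenylstannanes, the standard route to unsymmetrical divinyl ketones. No ring is closed and no stereocentre is created; the four ring stereocentres are spectators in a neutral medium, and the exo-methylene and the E-alkene are kept because every elementary step is stereoretentive at sp2 carbon. The step needs carbonylative rather than direct coupling, which is secured by CO overpressure, by LiCl, and by the α-branched, hindered alkenylpalladium, whose slow transmetalation leaves time for CO insertion. It also needs survival of the O–O bond, which is helped by the peroxy ketal (no O–H and no C–H on the peroxide carbons), by a phosphine-free, weakly reducing arsine ligand, and by the low temperature; dialkyl peroxides and peroxy ketals have been carried through Pd(0) cross-couplings. The silyl caps on C3 and C4 leave no hydroxyl that could capture the acylpalladium intermediate.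

Step 17
Reactants: 25 protected target
Product: 26 target CNP0239240.1
Conditions: HF (48 % aq.), MeCN, 0 °C → rt (plastic vessel)
Reagents that add atoms: none
Why: Global acidic deprotection: aqueous HF cleaves both TES ethers through Si–F formation and hydrolyses the acetone-derived peroxy ketal to the free hydroperoxide, and the absence of base avoids epoxidation of the enones by the hydroperoxide, epimerisation at C6 and migration of the exo-methylene.

**Compound list**
1 | (R)-(−)-carvone | C=C(C)[C@@H]1CC=C(C)C(=O)C1 | starting material
2 | (−)-cis-carveol, (1R,5R)-2-methyl-5-(prop-1-en-2-yl)cyclohex-2-en-1-ol | C=C(C)[C@@H]1CC=C(C)[C@H](O)C1 | intermediate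
3 | cis-carveol α-epoxide (epoxide, C5-OH and isopropenyl all α) | C=C(C)[C@@H]1C[C@@H]2O[C@]2(C)[C@H](O)C1 | intermediate
4 | C5 triethylsilyl ether of 3 | C=C(C)[C@@H]1C[C@@H]2O[C@]2(C)[C@H](O[Si](CC)(CC)CC)C1 | intermediate
5 | secondary ozonide of 4 (1,2,4-trioxolane at C7, not isolated) | CC1(OCOO1)[C@@H]2C[C@@H]3O[C@]3(C)[C@H](O[Si](CC)(CC)CC)C2 | intermediate
6 | C1-acetyl compound (α-epoxide, C5-OTES) | CC(=O)[C@@H]1C[C@@H]2O[C@]2(C)[C@H](O[Si](CC)(CC)CC)C1 | intermediate
7 | potassium enolate of 6 towards the methyl carbon (not isolated) | [K+].C=C([O-])[C@@H]1C[C@@H]2O[C@]2(C)[C@H](O[Si](CC)(CC)CC)C1 | intermediate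
8 | C7 enol triflate (α-epoxide, C5-OTES) | C=C(OS(=O)(=O)C(F)(F)F)[C@@H]1C[C@@H]2O[C@]2(C)[C@H](O[Si](CC)(CC)CC)C1 | intermediate
9 | C7 enol triflate epoxy alcohol (C5-OH α) | C=C(OS(=O)(=O)C(F)(F)F)[C@@H]1C[C@@H]2O[C@]2(C)[C@H](O)C1 | intermediate
10 | C7 enol triflate epoxy ketone (α-epoxide, C5 ketone) | C=C(OS(=O)(=O)C(F)(F)F)[C@@H]1C[C@@H]2O[C@]2(C)C(=O)C1 | intermediate
11 | C7 enol triflate diol ketone (C3-OH β, C4-OH α) | C=C(OS(=O)(=O)C(F)(F)F)[C@@H]1C[C@@H](O)[C@](C)(O)C(=O)C1 | intermediate
12 | 3,4-bis(triethylsilyl) ether of 11 | C=C(OS(=O)(=O)C(F)(F)F)[C@@H]1C[C@@H](O[Si](CC)(CC)CC)[C@](C)(O[Si](CC)(CC)CC)C(=O)C1 | intermediate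
13 | C5 trimethylsilyl enol ether (C5=C6) of 12 | C=C(OS(=O)(=O)C(F)(F)F)[C@@H]1C[C@@H](O[Si](CC)(CC)CC)[C@](C)(O[Si](CC)(CC)CC)C(O[Si](C)(C)C)=C1 | intermediate
14 | C5–C6 β-silyloxy epoxide (not isolated) | C=C(OS(=O)(=O)C(F)(F)F)[C@@H]1C[C@@H](O[Si](CC)(CC)CC)[C@](C)(O[Si](CC)(CC)CC)[C@@]2(O[Si](C)(C)C)O[C@H]21 | intermediate
15 | C6β trimethylsilyloxy ketone (not isolated) | C=C(OS(=O)(=O)C(F)(F)F)[C@@H]1C[C@@H](O[Si](CC)(CC)CC)[C@](C)(O[Si](CC)(CC)CC)C(=O)[C@H]1O[Si](C)(C)C | intermediate
16 | C6β-hydroxy ketone | C=C(OS(=O)(=O)C(F)(F)F)[C@@H]1C[C@@H](O[Si](CC)(CC)CC)[C@](C)(O[Si](CC)(CC)CC)C(=O)[C@H]1O | intermediate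
17 | isovaleryl chloride | CC(C)CC(=O)Cl | starting material
18 | C7 enol triflate of the fully oxidised core (3,4-bis-TES, C6β isovalerate) | C=C(OS(=O)(=O)C(F)(F)F)[C@@H]1C[C@@H](O[Si](CC)(CC)CC)[C@](C)(O[Si](CC)(CC)CC)C(=O)[C@H]1OC(=O)CC(C)C | intermediate
19 | 2-methylbut-3-yn-2-ol | CC(C)(O)C#C | starting material
20 | 3-hydroperoxy-3-methylbut-1-yne | C#CC(C)(C)OO | intermediate
21 | 2-methoxypropene | C=C(C)OC | starting material
22 | 3-(2-methoxypropan-2-ylperoxy)-3-methylbut-1-yne | C#CC(C)(C)OOC(C)(C)OC | intermediate
23 | (E)-tributyl[3-(2-methoxypropan-2-ylperoxy)-3-methylbut-1-enyl]stannane | CCCC[Sn](CCCC)(CCCC)/C=C/C(C)(C)OOC(C)(C)OC | intermediate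
24 | carbon monoxide | [C-]#[O+] | starting material
25 | protected target (C11 peroxy ketal, 3,4-bis-TES, C6 isovalerate) | C=C(C(=O)/C=C/C(C)(C)OOC(C)(C)OC)[C@@H]1C[C@@H](O[Si](CC)(CC)CC)[C@](C)(O[Si](CC)(CC)CC)C(=O)[C@H]1OC(=O)CC(C)C | intermediate
26 | CNP0239240.1, (1S,3R,4S,6S) in the locants used here | C=C(C(=O)/C=C/C(C)(C)OO)[C@@H]1C[C@@H](O)[C@](C)(O)C(=O)[C@H]1OC(=O)CC(C)C | target

**Step count**
Total step count: 17.
Longest linear sequence: 14 steps (steps 1–12, 16, 17).

**Steps most likely to fail**

Step 16.
- What may go wrong: palladium(0) or the arsine may cleave the O–O bond or ionise the tertiary allylic C11–O bond of 23 or 25. Transmetalation may also overtake CO insertion, so that the two alkenyl groups join without C8.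
- Fallback (sets out from 18, comes back at 25): palladium and peroxide are kept apart. Triflate 18 is coupled under the same catalyst with 24 and commercial tributyl(vinyl)stannane to the parent divinyl ketone F1, which still takes C8 from CO.
- Separately, 2-methylbut-2-ene is photooxygenated (O2, tetraphenylporphyrin, hν, CH2Cl2; Schenck ene reaction) to 3-hydroperoxy-3-methylbut-1-ene F2. This is separated from its secondary regioisomer and ketalised with 21 (PPTS) to the alkenyl peroxy ketal F3.
- Cross-metathesis of F1 with an excess of F3 (Hoveyda–Grubbs II, CH2Cl2, 40 °C) should engage only the monosubstituted vinyl group, since the 1,1-disubstituted C7 methylene is inert, and should give the E-enone 25.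

Step 15.
- What may go wrong: the tin hydride, or stannyl radicals formed from it, may reduce the peroxide. Tin may also be delivered in part to the internal alkyne carbon.
- Fallback (sets out from 22, comes back at 25, by-passing 23): tin is replaced by boron. Alkyne 22 is hydroborated with pinacolborane (dicyclohexylborane cat., neat, rt), a syn and terminal-selective addition, to the (E)-alkenyl pinacol boronate F4.
- F4 is joined to 18 and 24 in a carbonylative Suzuki–Miyaura coupling (Pd(OAc)2, AsPh3, CsF, THF, CO 1 atm, rt). This is a known way from enol triflates and alkenylboron reagents to divinyl ketones, and it makes the same two bonds.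

Step 8.
- What may go wrong: the protonated epoxy ketone may undergo an acyl shift with ring contraction. Opening may also be slow enough that regiocontrol and the vinyl triflate suffer.
- Fallback (sets out from 9, comes back at 11, by-passing 10): the epoxide is opened at the alcohol oxidation level and the ketone is made afterwards by a site-selective oxidation.
- Epoxy alcohol 9 is hydrolysed (HClO4 cat., THF/H2O) by the same diaxial attack at C3, here assisted by the inductive deactivation of C4 by the C5 hydroxyl, to the C3β,C4α,C5α-triol F5.
- Dibutyltin oxide (MeOH, reflux) can bridge only the cis C4/C5 pair, not the trans-diaxial C3/C4 pair, and should give the C4,C5-stannylene acetal F6. Brominolysis with NBS (CHCl3, rt) oxidises its secondary C5 carbinol to the ketone and delivers 11 with C3-OH untouched.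

**Further compounds**
F1 | step 16 | parent divinyl ketone (C9=C10 vinyl; 3,4-bis-TES; C6β isovalerate) | C=CC(=O)C(=C)[C@@H]1C[C@@H](O[Si](CC)(CC)CC)[C@](C)(O[Si](CC)(CC)CC)C(=O)[C@H]1OC(=O)CC(C)C
F2 | step 16 | 3-hydroperoxy-3-methylbut-1-ene | C=CC(C)(C)OO
F3 | step 16 | 3-(2-methoxypropan-2-ylperoxy)-3-methylbut-1-ene | C=CC(C)(C)OOC(C)(C)OC
F4 | step 15 | (E)-2-[3-(2-methoxypropan-2-ylperoxy)-3-methylbut-1-enyl]-4,4,5,5-tetramethyl-1,3,2-dioxaborolane | CC1(C)OB(/C=C/C(C)(C)OOC(C)(C)OC)OC1(C)C
F5 | step 8 | C7 enol triflate triol (C3-OH β, C4-OH α, C5-OH α) | C=C(OS(=O)(=O)C(F)(F)F)[C@@H]1C[C@@H](O)[C@](C)(O)[C@H](O)C1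
F6 | step 8 | C4,C5-O-dibutylstannylene acetal of F5 | C=C(OS(=O)(=O)C(F)(F)F)[C@@H]1C[C@@H](O)[C@]2(C)O[Sn](CCCC)(CCCC)O[C@@H]2C1
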